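**Retrosynthetic overview**

1. Feature: the target is a bicyclo[3.2.1]octane (labels: C1 allyl bridgehead, C2 CH2, C3 CH–OMe, C4 C=O, C5 OMe bridgehead, C6 CH–aryl, C7 CH–Me, C8 CH–OAc; cyclopentane C1–C7–C6–C5–C8, cyclohexanone C1–C2–C3–C4–C5–C8). The array C8–O / fully substituted C5–OMe / C4=O is read as the imprint of a 1,2-shift of C6 from C4 to C5. These labels are kept for every bicyclic intermediate (labels, not locants).
2. Endgame: C3–H by conjugate reduction and exo protonation of the C2=C3 3-methoxy enone 31; C3–O by hydroxylation of the C4 ketone, oxidation and O-methylation; acetyl on the C8 oxygen.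
3. Key disconnection C5–C6: ketol 23 from bicyclo[2.2.2]octene 21 (C4 bridgehead OH, C5(OMe)=C8 enol ether) by epoxidation of C5=C8 and semipinacol shift. This converts the bicyclo[2.2.2]octane into the bicyclo[3.2.1]octane.
4. 21 from keto imide 15 (ketone to methyl enol ether, acyl to CH3, desilylation). 15 by double Michael addition (C4–C6, then C7–C1) of the dienolate of silyloxy enone 7 to cinnamoyl imide 11; this closes the bicyclo[2.2.2]octane on the purchased six-membered ring and sets C1, C4, C6 and C7.
5. 7 from 3-ethoxycyclohex-2-en-1-one (allyl addition with carbonyl transposition, α′-hydroxylation, silylation); 11 from (E)-3,4-dimethoxycinnamic acid and (S)-4-benzyloxazolidin-2-one.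

Key step: step 11

Assumption: the face selectivity of step 5 is assigned from the lithium-chelated syn-s-cis conformer of imide 11; should the adduct prove antipodal, (R)-4-benzyloxazolidin-2-one would replace 9 and nothing else would change.

**Route**

Step 1
Reactants: 1 3-ethoxycyclohex-2-en-1-one; 2 allylmagnesium bromide
Product: 4 3-allylcyclohex-2-en-1-one, via bromomagnesium alkoxide 3 (not isolated)
Conditions: CH2=CHCH2MgBr (1.2 equiv), THF, 0 °C; then 1 M aq HCl, 0 °C, 15 min
Reagents that add atoms: water, O
Why: Stork–Danheiser transposition, in which 1,2-addition of the Grignard reagent to the vinylogous ester and brief cold acid hydrolysis with loss of the tertiary hydroxyl move the carbonyl and leave the allyl group on the β-carbon, the short acid contact being chosen so that the skipped diene is not drawn into conjugation.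

Step 2
Reactants: 4 3-allylcyclohex-2-en-1-one
Product: 6 3-allyl-6-hydroxycyclohex-2-en-1-one (racemic), via potassium dienolate 5 (not isolated)
Conditions: KN(SiMe3)2 (1.1 equiv), THF, −78 °C; 2-(phenylsulfonyl)-3-phenyloxaziridine (1.3 equiv), −78 °C; aq NH4Cl
Reagents that add atoms: 2-(phenylsulfonyl)-3-phenyloxaziridine, O=S(=O)(c1ccccc1)N1OC1c1ccccc1
Why: Kinetic deprotonation of an enone by a hindered amide base should occur at the α′-carbon to give the cross-conjugated dienolate, and its oxidation by the N-sulfonyloxaziridine (electrophilic enolate hydroxylation) installs the oxygen that becomes the C4 bridgehead hydroxyl; the new carbinol centre is left racemic because it becomes trigonal again in step 5.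

Step 3
Reactants: 6 3-allyl-6-hydroxycyclohex-2-en-1-one
Product: 7 3-allyl-6-(tert-butyldimethylsilyloxy)cyclohex-2-en-1-one (racemic)
Conditions: TBSCl, imidazole, DMF, 23 °C
Reagents that add atoms: tert-butyldimethylsilyl chloride, CC(C)(C)[Si](C)(C)Cl
Why: Imidazole-promoted O-silylation of the secondary ketol hydroxyl gives a silyl ether that tolerates amide bases, hydrides and mesylation and is later removed by fluoride without harm to the enol ether.

Step 4
Reactants: 8 (E)-3-(3,4-dimethoxyphenyl)acrylic acid; 9 (S)-4-benzyloxazolidin-2-one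
Product: 11 (S)-4-benzyl-3-[(E)-3-(3,4-dimethoxyphenyl)prop-2-enoyl]oxazolidin-2-one, via mixed pivalic anhydride 10 (not isolated)
Conditions: Me3CCOCl, Et3N, THF, −20 °C; then 9, LiCl, 23 °C
Reagents that add atoms: none
Why: N-Acylation of the oxazolidinone through the mixed pivalic anhydride is a standard entry to enoyl imides, leaves the E-alkene untouched and carries the benzyl-bearing centre over unchanged from 9.

Step 5
Reactants: 7 3-allyl-6-(tert-butyldimethylsilyloxy)cyclohex-2-en-1-one; 11 (S)-4-benzyl-3-[(E)-3-(3,4-dimethoxyphenyl)prop-2-enoyl]oxazolidin-2-one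
Product: 15 bicyclic keto imide (1-allyl-4-silyloxybicyclo[2.2.2]octan-5-one; C6-aryl syn to C2–C3; C7-acyl syn to C5–C8), via lithium dienolate 12 (not isolated), via Michael adduct enolate 13 (not isolated), via bicyclic lithium enolate 14 (not isolated)
Conditions: LiN(iPr)2 (1.05 equiv), THF, −78 °C, 45 min; then 11, −78 → −20 °C; aq NH4Cl
Reagents that add atoms: none
Why: Double Michael addition (anionic formal Diels–Alder reaction) in which the oxygen-bearing enolate carbon C4 adds to the β-carbon of the chelated imide on the face away from the benzyl group (sets C6), the lithium bridge between the enolate oxygen and the imide carbonyls holds the acyl group over the enolate (endo topicity, sets C4 relative to C6), and the (Z)-imide enolate 13 then closes on the allyl-bearing enone carbon to give the quaternary C1 and the C7 centre with aryl and acyl trans as in the E-alkene.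

Step 6
Reactants: 15 bicyclic keto imide
Product: 17 C5(OMe)=C8 methyl enol ether of 15, via potassium enolate 16 (not isolated)
Conditions: KN(SiMe3)2 (1.1 equiv), THF–DMPU, −78 °C; Me2SO4, −78 → 0 °C
Reagents that add atoms: dimethyl sulfate, COS(=O)(=O)OC
Why: Enolate O-alkylation, since the ketone can enolise only towards C8 (C4 is a bridgehead and the imide α-hydrogen at C7 cannot reach a planar enolate without severe allylic strain) and a potassium enolate in a dipolar aprotic cosolvent should react with the hard sulfate electrophile on oxygen.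

Step 7
Reactants: 17 methyl enol ether imide
Product: 18 primary alcohol (C7–CH2OH)
Conditions: LiBH4, MeOH (1.1 equiv), Et2O, 0 °C
Reagents that add atoms: none
Why: Reductive cleavage of the N-acyl oxazolidinone by LiBH4 should give the primary alcohol and release the auxiliary, while the enol ether, the silyl ether and the alkenes are inert to borohydride and no stereocentre is touched.

Step 8
Reactants: 18 primary alcohol
Product: 19 primary mesylate (C7–CH2OMs)
Conditions: MsCl, Et3N, CH2Cl2, 0 °C
Reagents that add atoms: methanesulfonyl chloride, CS(=O)(=O)Cl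
Why: Sulfonylation of the primary alcohol under amine-buffered conditions is compatible with the acid-labile enol ether.

Step 9
Reactants: 19 primary mesylate
Product: 20 C7-methyl compound (silyl ether of 21)
Conditions: LiEt3BH (3 equiv), THF, 0 → 50 °C
Reagents that add atoms: none
Why: SN2 displacement of the primary mesylate by the strongly nucleophilic hydride LiEt3BH (reductive deoxygenation) turns the former acyl carbon into the C7 methyl group without touching the C7 centre.

Step 10
Reactants: 20 C7-methyl silyl ether
Product: 21 1-allyl-4-hydroxy-5-methoxybicyclo[2.2.2]octene (C5=C8 enol ether; C6-aryl syn to C2–C3; C7-methyl syn to C5=C8)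
Conditions: Bu4NF (3 equiv), THF, 50 °C
Reagents that add atoms: none
Why: Fluoride-induced desilylation frees the bridgehead C4 hydroxyl under basic conditions that keep the methyl enol ether intact.

Step 11
Reactants: 21 1-allyl-4-hydroxy-5-methoxybicyclo[2.2.2]octene
Product: 23 1-allyl-8-hydroxy-5-methoxybicyclo[3.2.1]octan-4-one (6-endo-aryl; 7-exo-methyl; C8–OH on the side of the C2–C4 bridge), via epoxy acetal 22 (not isolated)
Conditions: DMDO (1.05 equiv, dried acetone solution), CH2Cl2, 4 Å MS, −78 → 0 °C
Reagents that add atoms: dimethyldioxirane, CC1(C)OO1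
Why: Neutral, electrophilic DMDO should epoxidise the electron-rich C5=C8 enol ether, and not the monosubstituted allyl alkene or the arene, from the face turned to the C2–C3 bridge because the C7 methyl group leans over the other face, which sets C8 with its oxygen on the side of the future three-carbon bridge. The 2-methoxyoxirane 22, activated by a hydrogen bond from the adjacent C4 hydroxyl, opens at the acetal carbon C5 towards an oxocarbenium ion, and the C4–C6 bond, antiperiplanar to the breaking C5–O bond, migrates to C5 while the C4–O bond becomes the carbonyl and the proton passes to the C8 alkoxide. The closest known reaction type is the semipinacol rearrangement of 2,3-epoxy alcohols, here started from an epoxy acetal of the kind formed in the first stage of a Rubottom oxidation. Both rings of the bicyclo[3.2.1]octane result from this one suprafacial 1,2-alkyl shift and not from a chain cyclisation: the new C5–C6 bond closes the cyclopentane C1–C7–C6–C5–C8 by contraction of the ring C1–C8–C5–C4–C6–C7, and loss of the C4–C6 bond leaves C1–C2–C3–C4–C5–C8 as the cyclohexanone. C5 is fixed by inversion at the acetal carbon (C6 enters anti to the leaving oxygen) within the bridged frame, and C6 migrates with retention. The step needs selection between C6 and C3 as migrating carbons, which is secured by the anti alignment of C6, its benzylic secondary nature and the syn position of C3 relative to the leaving oxygen.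

Step 12
Reactants: 23 8-hydroxy-5-methoxybicyclo[3.2.1]octan-4-one
Product: 24 8-acetate of 23
Conditions: Ac2O, DMAP, pyridine, CH2Cl2, 23 → 40 °C
Reagents that add atoms: acetic anhydride, CC(=O)OC(C)=O
Why: DMAP-catalysed acylation of the hindered secondary C8 alcohol is placed here so that the β-hydroxy ketone is protected against retro-aldol cleavage in the following steps and no base is needed after C3 is set.

Step 13
Reactants: 24 keto acetate
Product: 25 C3=C4 trimethylsilyl enol ether of 24
Conditions: TMSOTf, Et3N, CH2Cl2, 0 °C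
Reagents that add atoms: trimethylsilyl trifluoromethanesulfonate, C[Si](C)(C)OS(=O)(=O)C(F)(F)F
Why: Soft enolisation (silyl enol ether formation) can occur only towards C3 because C5 is quaternary, so the enol ether should form regiospecifically while the acetate is untouched.

Step 14
Reactants: 25 trimethylsilyl enol ether
Product: 28 3-exo-hydroxy-4-ketone, via silyloxy epoxide 26 (not isolated), via silyloxy ketone 27 (not isolated)
Conditions: DMDO (1.05 equiv), acetone/CH2Cl2, −78 → −20 °C; then aq citric acid, THF, 23 °C
Reagents that add atoms: dimethyldioxirane, CC1(C)OO1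
Why: Rubottom oxidation, in which DMDO epoxidises the silyl enol ether from the exo face in preference to the allyl group, the silyloxy epoxide rearranges by 1,4-silyl shift and mild acid frees the C3 hydroxyl, whose exo configuration is of no consequence because C3 becomes trigonal in step 15.

Step 15
Reactants: 28 3-hydroxy-4-ketone
Product: 30 diosphenol (C2=C3 enol of the 3,4-dione), via diketone 29 (not isolated)
Conditions: DMP (1.3 equiv), CH2Cl2, 0 → 23 °C
Reagents that add atoms: none
Why: Periodinane oxidation of the ketol gives the 3,4-diketone, which can enolise only towards C2 and should therefore rest as the diosphenol, with no risk to the allyl group or the acetate.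

Step 16
Reactants: 30 diosphenol
Product: 31 3-methoxybicyclo[3.2.1]oct-2-en-4-one (diosphenol methyl ether)
Conditions: MeI, K2CO3, acetone, 40 °C
Reagents that add atoms: iodomethane, CI
Why: Williamson-type O-alkylation of the acidic enol hydroxyl under K2CO3 in acetone, conditions the acetate survives, should give the methyl ether because carbon C2 is shielded by the quaternary C1.

Step 17
Reactants: 31 3-methoxy-2-en-4-one
Product: 33 target CNP0344493.1, via copper enolate 32 (not isolated)
Conditions: [(Ph3P)CuH]6 (0.4 equiv), H2O (5 equiv), degassed benzene, 23 °C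
Reagents that add atoms: none
Why: Conjugate reduction by the phosphine copper hydride delivers hydride to C2 and spares the allyl group, the acetate and the ketone, and the copper enolate is protonated by water at C3 from the open exo face (the endo face lies under the endo C6-aryl group), which places hydrogen exo and methoxy endo as in the target under neutral conditions that do not equilibrate the new centre.

**Compound list**

1 | 3-ethoxycyclohex-2-en-1-one | CCOC1=CC(=O)CCC1 | starting material
2 | allylmagnesium bromide | C=CC[Mg]Br | starting material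
3 | bromomagnesium 1-allyl-3-ethoxycyclohex-2-en-1-olate (racemic) | C=CCC1(O[Mg]Br)C=C(OCC)CCC1 | intermediate
4 | 3-allylcyclohex-2-en-1-one | C=CCC1=CC(=O)CCC1 | intermediate
5 | potassium cross-conjugated dienolate of 4 | C=CCC1=CC([O-])=CCC1.[K+] | intermediate
6 | 3-allyl-6-hydroxycyclohex-2-en-1-one (racemic) | C=CCC1=CC(=O)C(O)CC1 | intermediate
7 | 3-allyl-6-(tert-butyldimethylsilyloxy)cyclohex-2-en-1-one (racemic) | C=CCC1=CC(=O)C(O[Si](C)(C)C(C)(C)C)CC1 | intermediate
8 | (E)-3-(3,4-dimethoxyphenyl)acrylic acid | COc1ccc(/C=C/C(=O)O)cc1OC | starting material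
9 | (S)-4-benzyloxazolidin-2-one | O=C1N[C@@H](Cc2ccccc2)CO1 | starting material
10 | mixed anhydride of 8 and pivalic acid | COc1ccc(/C=C/C(=O)OC(=O)C(C)(C)C)cc1OC | intermediate
11 | (S)-4-benzyl-3-[(E)-3-(3,4-dimethoxyphenyl)prop-2-enoyl]oxazolidin-2-one | COc1ccc(/C=C/C(=O)N2[C@@H](Cc3ccccc3)COC2=O)cc1OC | intermediate
12 | lithium cross-conjugated dienolate of 7 | C=CCC1=CC([O-])=C(O[Si](C)(C)C(C)(C)C)CC1.[Li+] | intermediate
13 | lithium (Z)-imide enolate after the first Michael addition (C4–C6 bond formed, cyclohexenone intact) | C=CCC1=CC(=O)[C@@](O[Si](C)(C)C(C)(C)C)([C@H](c2ccc(OC)c(OC)c2)/C=C(\[O-])N2[C@@H](Cc3ccccc3)COC2=O)CC1.[Li+] | intermediate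
14 | lithium C5=C8 enolate of 15 | C=CC[C@]12CC[C@@](O[Si](C)(C)C(C)(C)C)(C([O-])=C2)[C@H](c3ccc(OC)c(OC)c3)[C@H]1C(=O)N1[C@@H](Cc3ccccc3)COC1=O.[Li+] | intermediate
15 | 1-allyl-4-(tert-butyldimethylsilyloxy)bicyclo[2.2.2]octan-5-one (target labels) with C6 3,4-dimethoxyphenyl syn to the C2–C3 bridge and C7 [(S)-4-benzyl-2-oxooxazolidin-3-yl]carbonyl syn to the C5–C8 bridge, aryl and acyl trans | C=CC[C@]12CC[C@@](O[Si](C)(C)C(C)(C)C)(C(=O)C2)[C@H](c3ccc(OC)c(OC)c3)[C@H]1C(=O)N1[C@@H](Cc3ccccc3)COC1=O | intermediate
16 | potassium C5=C8 enolate of 15 | C=CC[C@]12CC[C@@](O[Si](C)(C)C(C)(C)C)(C([O-])=C2)[C@H](c3ccc(OC)c(OC)c3)[C@H]1C(=O)N1[C@@H](Cc3ccccc3)COC1=O.[K+] | intermediate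
17 | C5(OMe)=C8 methyl enol ether of 15 | C=CC[C@]12CC[C@@](O[Si](C)(C)C(C)(C)C)(C(OC)=C2)[C@H](c3ccc(OC)c(OC)c3)[C@H]1C(=O)N1[C@@H](Cc3ccccc3)COC1=O | intermediate
18 | primary alcohol: as 17 with CH2OH on C7 | C=CC[C@]12CC[C@@](O[Si](C)(C)C(C)(C)C)(C(OC)=C2)[C@H](c3ccc(OC)c(OC)c3)[C@H]1CO | intermediate
19 | methanesulfonate of 18 | C=CC[C@]12CC[C@@](O[Si](C)(C)C(C)(C)C)(C(OC)=C2)[C@H](c3ccc(OC)c(OC)c3)[C@H]1COS(C)(=O)=O | intermediate
20 | tert-butyldimethylsilyl ether of 21 (C7 methyl) | C=CC[C@]12CC[C@@](O[Si](C)(C)C(C)(C)C)(C(OC)=C2)[C@H](c3ccc(OC)c(OC)c3)[C@H]1C | intermediate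
21 | 1-allyl-4-hydroxy-5-methoxybicyclo[2.2.2]octene with C5=C8 enol ether, C6 3,4-dimethoxyphenyl syn to the C2–C3 bridge, C7 methyl syn to the C5=C8 bridge | C=CC[C@]12CC[C@@](O)(C(OC)=C2)[C@H](c3ccc(OC)c(OC)c3)[C@H]1C | intermediate
22 | C5–C8 epoxide of 21 (epoxy acetal, oxygen on the face turned to the C2–C3 bridge) | C=CC[C@]12CC[C@@](O)([C@@]3(OC)O[C@@H]23)[C@H](c4ccc(OC)c(OC)c4)[C@H]1C | intermediate
23 | 1-allyl-8-hydroxy-5-methoxybicyclo[3.2.1]octan-4-one with 6-endo-(3,4-dimethoxyphenyl) (towards the C2–C4 bridge), 7-exo-methyl (towards C8), C8–OH on the side of the C2–C4 bridge | C=CC[C@]12CCC(=O)[C@](OC)([C@H](c3ccc(OC)c(OC)c3)[C@H]1C)[C@H]2O | intermediate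
24 | 8-acetate of 23 | C=CC[C@]12CCC(=O)[C@](OC)([C@H](c3ccc(OC)c(OC)c3)[C@H]1C)[C@H]2OC(C)=O | intermediate
25 | C3=C4 trimethylsilyl enol ether of 24 | C=CC[C@]12CC=C(O[Si](C)(C)C)[C@](OC)([C@H](c3ccc(OC)c(OC)c3)[C@H]1C)[C@H]2OC(C)=O | intermediate
26 | exo C3–C4 epoxide of 25 | C=CC[C@]12C[C@H]3O[C@@]3(O[Si](C)(C)C)[C@](OC)([C@H](c4ccc(OC)c(OC)c4)[C@H]1C)[C@H]2OC(C)=O | intermediate
27 | 3-exo-trimethylsilyloxy-4-ketone | C=CC[C@]12C[C@@H](O[Si](C)(C)C)C(=O)[C@](OC)([C@H](c3ccc(OC)c(OC)c3)[C@H]1C)[C@H]2OC(C)=O | intermediate
28 | 3-exo-hydroxy-4-ketone | C=CC[C@]12C[C@@H](O)C(=O)[C@](OC)([C@H](c3ccc(OC)c(OC)c3)[C@H]1C)[C@H]2OC(C)=O | intermediate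
29 | 3,4-diketone | C=CC[C@]12CC(=O)C(=O)[C@](OC)([C@H](c3ccc(OC)c(OC)c3)[C@H]1C)[C@H]2OC(C)=O | intermediate
30 | diosphenol: 3-hydroxybicyclo[3.2.1]oct-2-en-4-one | C=CC[C@]12C=C(O)C(=O)[C@](OC)([C@H](c3ccc(OC)c(OC)c3)[C@H]1C)[C@H]2OC(C)=O | intermediate
31 | 3-methoxybicyclo[3.2.1]oct-2-en-4-one (diosphenol methyl ether) | C=CC[C@]12C=C(OC)C(=O)[C@](OC)([C@H](c3ccc(OC)c(OC)c3)[C@H]1C)[C@H]2OC(C)=O | intermediate
32 | monovalent copper C3=C4 enolate of 33 | C=CC[C@]12CC(OC)=C([O-])[C@](OC)([C@H](c3ccc(OC)c(OC)c3)[C@H]1C)[C@H]2OC(C)=O.[Cu+] | intermediate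
33 | CNP0344493.1: 8-acetoxy-1-allyl-6-endo-(3,4-dimethoxyphenyl)-3-endo,5-dimethoxy-7-exo-methylbicyclo[3.2.1]octan-4-one (3-OMe towards the C6–C7 bridge, 8-OAc on the side of the C2–C4 bridge) | C=CC[C@]12C[C@H](OC)C(=O)[C@](OC)([C@H](c3ccc(OC)c(OC)c3)[C@H]1C)[C@H]2OC(C)=O | target

**Step count**

Total: 17 steps. Longest linear sequence: 16 steps (steps 1–3 and 5–17; step 4 is a one-step side branch).

**Steps most likely to fail**

Step 5 (double Michael addition). The base may remove a γ-hydrogen (ring C4′ or the doubly allylic side-chain CH2) instead of the oxygen-bearing α′-hydrogen. The fully substituted enolate carbon may add only slowly to the β-aryl acceptor. The auxiliary may discriminate the faces incompletely. The fallback gives up auxiliary control in favour of a smaller acceptor and a resolution; it sets out from 7 and 8 and comes back at 18. Acid 8 is esterified (MeOH, cat. H2SO4, reflux) to methyl (E)-3-(3,4-dimethoxyphenyl)acrylate F1. The dienolate 12 (from 7, LiN(iPr)2, THF, −78 °C) is combined with F1 to give the racemic keto ester F2 with the relative configuration of 15. Enolate O-methylation as in step 6 gives the racemic enol ether ester F3. Reduction (LiAlH4, Et2O, 0 °C) gives the racemic alcohol F4, which is resolved by preparative chromatography on a chiral stationary phase to give 18.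

Step 11 (epoxidation and semipinacol shift). The epoxy acetal or the oxocarbenium ion may be intercepted by adventitious water before the shift, ending in hydrolysis to the ketol. C3 may migrate in competition with C6. Excess oxidant may reach the allyl group. The fallback replaces the epoxide-triggered shift by a classical α-ketol rearrangement; it sets out from 21 and comes back at 24. Compound 21 is oxidised with DMDO in wet acetone and the epoxy acetal is deliberately hydrolysed (dilute aqueous AcOH, THF) to 1-allyl-4,8-dihydroxybicyclo[2.2.2]octan-5-one F5 (C8–OH on the face turned to the C2–C3 bridge). The secondary C8 hydroxyl alone is acetylated (Ac2O, pyridine, DMAP) to F6. Lewis acid (BF3·OEt2, CH2Cl2, 0 → 23 °C) then moves C6 from C4 to the C5 carbonyl carbon, as bridgehead ketols of bicyclo[2.2.2]octanones are known to do, and gives the 5-hydroxy-4-ketone F7 with the bicyclo[3.2.1] skeleton. The tertiary hydroxyl is methylated (MeOTf, 2,6-di-tert-butyl-4-methylpyridine, CH2Cl2) to 24.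

Step 6 (enolate O-methylation). Methylation may take place on carbon C8 instead of oxygen, and the base may also attack the imide α-position. The fallback replaces enolate alkylation by acetal formation and elimination; it sets out from 15 and comes back at 17. Ketone 15 is converted with MeOSiMe3 and catalytic TMSOTf (CH2Cl2, −78 → −20 °C) into the dimethyl ketal F8. TMSOTf and iPr2NEt (CH2Cl2, −20 → 23 °C) then remove one methoxy group as its silyl ether in the only possible direction (towards C8) to give 17.

**Further compounds**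

F1 | step 5 | methyl (E)-3-(3,4-dimethoxyphenyl)acrylate | COC(=O)/C=C/c1ccc(OC)c(OC)c1
F2 | step 5 | racemic methyl ester analogue of 15 (one enantiomer drawn, relative configuration as in 15) | C=CC[C@]12CC[C@@](O[Si](C)(C)C(C)(C)C)(C(=O)C2)[C@H](c3ccc(OC)c(OC)c3)[C@H]1C(=O)OC
F3 | step 5 | racemic methyl ester analogue of 17 (one enantiomer drawn) | C=CC[C@]12CC[C@@](O[Si](C)(C)C(C)(C)C)(C(OC)=C2)[C@H](c3ccc(OC)c(OC)c3)[C@H]1C(=O)OC
F4 | step 5 | racemate of alcohol 18 (one enantiomer drawn) | C=CC[C@]12CC[C@@](O[Si](C)(C)C(C)(C)C)(C(OC)=C2)[C@H](c3ccc(OC)c(OC)c3)[C@H]1CO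
F5 | step 11 | 1-allyl-4,8-dihydroxybicyclo[2.2.2]octan-5-one with aryl and methyl as in 21, C8–OH towards the C2–C3 bridge | C=CC[C@]12CC[C@@](O)(C(=O)[C@H]2O)[C@H](c3ccc(OC)c(OC)c3)[C@H]1C
F6 | step 11 | 8-acetate of F5 | C=CC[C@]12CC[C@@](O)(C(=O)[C@H]2OC(C)=O)[C@H](c3ccc(OC)c(OC)c3)[C@H]1C
F7 | step 11 | 8-acetoxy-1-allyl-5-hydroxybicyclo[3.2.1]octan-4-one (5-O-desmethyl analogue of 24) | C=CC[C@]12CCC(=O)[C@](O)([C@H](c3ccc(OC)c(OC)c3)[C@H]1C)[C@H]2OC(C)=O
F8 | step 6 | C5 dimethyl ketal of 15 | C=CC[C@]12CC[C@@](O[Si](C)(C)C(C)(C)C)(C(OC)(OC)C2)[C@H](c3ccc(OC)c(OC)c3)[C@H]1C(=O)N1[C@@H](Cc3ccccc3)COC1=O
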